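**Plan**

1. Atom numbering used below: C1 = ester CH next to the CMe2 carbon C11; C2 = CH2; C3 = second ester CH; C4 = methyl-bearing cyclobutane carbon; C5, C6, C7 = cyclobutane CH's bonded to C10, C11, C8; C8 = C=O; C9 = CH2; C10 = CHMe.
2. Retrosynthesis: remove the angelates and the C8 oxidation level; cut C4–C7 (cyclobutane) to a cis-fused bicyclic 1,3-dione with a C7 tosylate; cut C1–C2 and C3–C4 together, taking C2–C3 out of the seven-membered ring as dichloroketene, to a cyclopentanone; cut out C4 (CHMe insertion) and then C1–C5/C6–C11 (ketene [2+2]) to the silyl dienol ether of (S)-5-methylcyclohex-2-enone, made from (S)-pulegone.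
3. Enabling feature: in the seven-membered ring C1–C2–C3–C4–C5–C6–C11 the two oxygens sit 1,3 across the lone methylene C2, and C1 is flanked by the quaternary C11. This is the retron of a cyclopentanone (C1, C4, C5, C6, C11) that can enolise only toward C4 and takes up C2–C3 between C1 and C4.
4. Forward order: six-membered ring (chiral pool) → fused cyclobutanone → cyclopentanone → seven-membered ring by two-carbon insertion → cyclobutane by C4–C7 alkylation → reduction, esterification, C8 ketone.
5. Stereochemistry: C10 from pulegone; C5/C6 from suprafacial ketene addition anti to the C10 methyl; C7 from convex-face hydroboration followed by SN2 inversion; C4 from the geometry of the ring closure; C1/C3 from catalyst-controlled reduction.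

Key step: step 11

Remark: C4 (epimerisable) and the transient C1 carbinol of 12 and 13 are carried as epimer mixtures; they converge at 14 and 15.

**Step 1**
Reactants: 1 (S)-(−)-pulegone
Product: 2 (6S)-2,2,6-trimethyl-1-oxaspiro[2.5]octan-4-one (pulegone oxide; spiro epimers)
Conditions: 30% H2O2, LiOH (cat.), MeOH, 0 °C → rt
Reagents that add atoms: hydrogen peroxide, OO
Why: Weitz–Scheffer nucleophilic epoxidation of the tetrasubstituted enone; the new spiro centre is lost again in step 2 and the methyl centre is not touched.

**Step 2**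
Reactants: 2 pulegone oxide
Product: 3 (5S)-5-methyl-2-(phenylsulfanyl)cyclohexan-1-one (C2 epimers)
Conditions: PhSNa, THF, reflux; then H2O
Reagents that add atoms: sodium benzenethiolate, [Na+].[S-]c1ccccc1
Why: the thiolate opens the epoxide at the carbon alpha to the ketone and the tertiary alkoxide undergoes retro-aldol loss of acetone, the known degradation of pulegone oxide; the sulfur-bearing centre disappears in step 3.

**Step 3**
Reactants: 3 (5S)-5-methyl-2-(phenylsulfanyl)cyclohexan-1-one
Product: 5 (S)-5-methylcyclohex-2-en-1-one, via sulfoxide 4 (not isolated)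
Conditions: mCPBA, CH2Cl2, −78 °C; then CaCO3, toluene, 110 °C
Reagents that add atoms: none
Why: sulfide oxidation and thermal syn-elimination of the sulfoxide can only use the C3 hydrogens, so the conjugated enone should form with the methyl stereocentre intact.

**Step 4**
Reactants: 5 (S)-5-methylcyclohex-2-en-1-one
Product: 7 tert-butyl(dimethyl){[(5R)-5-methylcyclohexa-1,3-dien-1-yl]oxy}silane, via bromomagnesium dienolate 6 (not isolated)
Conditions: MeMgBr, FeCl3 (3 mol%), Et2O, −20 °C → rt; then TBSCl, Et3N, HMPA
Reagents that add atoms: tert-butyldimethylsilyl chloride, CC(C)(C)[Si](C)(C)Cl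
Why: iron-catalysed Grignard deprotonation removes a gamma-hydrogen (the CH2 next to the methyl-bearing carbon) to give the through-conjugated dienolate, and O-silylation should give the linear 1-siloxy-1,3-diene; no stereocentre is made (the descriptor changes to R only by priority).

**Step 5**
Reactants: 7 silyl dienol ether; 8 isobutyryl chloride
Product: 9 cis-fused 3-[(tert-butyldimethylsilyl)oxy]-5,8,8-trimethylbicyclo[4.2.0]oct-2-en-7-one (5-methyl trans to the C6–C7 bond)
Conditions: Et3N, toluene, 80 °C, slow addition of 8
Reagents that add atoms: none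
Why: Staudinger-type ketene–alkene [2+2] cycloaddition of dimethylketene made in situ, in which the ketene carbonyl carbon bonds to the diene terminus C5 (largest HOMO coefficient of a 1-oxy-diene, as in ketene additions to 1,3-dienes) and CMe2 to C6, suprafacially (cis fusion) and anti to the adjacent C10 methyl, which sets C5 and C6 relative to C10.

**Step 6**
Reactants: 9 cyclobutanone
Product: 10 cis-fused 6-[(tert-butyldimethylsilyl)oxy]-1,1,3,4-tetramethyl-1,3,3a,4,5,7a-hexahydro-2H-inden-2-one (C1 ketone; C4 epimers)
Conditions: CH3CHN2 (from N-ethyl-N-nitrosourea, 50% aq. KOH, Et2O, 0 °C), Et2O–MeOH, 0 °C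
Reagents that add atoms: diazoethane, CC=[N+]=[N-] (generated from N-ethyl-N-nitrosourea, CCN(N=O)C(N)=O)
Why: diazoalkane ring expansion of the strained cyclobutanone (Büchner–Curtius–Schlotterbeck reaction), in which the less substituted alpha-carbon C5 should migrate in preference to the quaternary C11 so that CHMe (C4) is inserted between C1 and C5; the C4 configuration is immaterial because C4 is enolised later.

**Step 7**
Reactants: 10 cyclopentanone
Product: 12 6-[(tert-butyldimethylsilyl)oxy]-1,1,3,4-tetramethyloctahydro-1H-indene-2,7-diol (C1 and C7 hydroxyls in route numbering; C7–OH trans to C8–OTBS and cis to H6), via C7-borane 11 (not isolated)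
Conditions: BH3·THF (3 equiv), THF, 0 °C → rt; then 3 M NaOH, 30% H2O2, 0 °C → rt
Reagents that add atoms: hydrogen peroxide, OO
Why: borane reduces the C1 ketone and hydroborates the silyl enol ether syn from the convex face (anti to the C11 substituent on C6) with boron at C7, beta to oxygen, and oxidation with retention should give the trans C7–OH/C8–OTBS pair; the C1 carbinol is a throw-away centre.

**Step 8**
Reactants: 12 diol
Product: 13 C7 mono-tosylate of 12
Conditions: TsCl, Et3N, Me3N·HCl (cat.), CH2Cl2, 0 °C → rt
Reagents that add atoms: 4-toluenesulfonyl chloride, Cc1ccc(cc1)S(Cl)(=O)=O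
Why: sulfonylation should select the C7 hydroxyl because the C1 hydroxyl lies between the quaternary C11 and the branched C4.

**Step 9**
Reactants: 13 hydroxy tosylate
Product: 14 keto tosylate (C1 ketone; C7–OTs; C8–OTBS; C4 epimers)
Conditions: Dess–Martin periodinane, CH2Cl2, rt
Reagents that add atoms: none
Why: Dess–Martin oxidation of the hindered secondary alcohol restores the C1 ketone without touching the tosylate or the silyl ether.

**Step 10**
Reactants: 14 keto tosylate
Product: 15 trimethylsilyl enol ether C1(OSiMe3)=C4(Me) of 14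
Conditions: TMSOTf, Et3N, CH2Cl2, 0 °C → rt
Reagents that add atoms: trimethylsilyl trifluoromethanesulfonate, C[Si](C)(C)OS(=O)(=O)C(F)(F)F
Why: soft enolisation; C11 is quaternary, so C4–H is the only alpha-hydrogen and a single tetrasubstituted silyl enol ether should form, in which the C4 epimers converge.

**Step 11**
Reactants: 15 silyl enol ether; 16 dichloroacetyl chloride
Product: 17 2,2-dichloro-3-(trimethylsilyloxy)cyclobutanone fused across C1–C4 (C3 carbonyl on C4; CCl2 = C2 on C1)
Conditions: Et3N, hexane–Et2O, rt, slow addition of 16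
Reagents that add atoms: none
Why: Dichloroketene, formed by dehydrochlorination of 16, is attacked at its carbonyl carbon (future C3) by the nucleophilic C4 of the enol ether, and the CCl2 carbon (future C2) closes onto the oxocarbenium carbon C1, a ketene–enol ether [2+2] cycloaddition of Staudinger type. The closest known reaction is the dichloroketene/silyl enol ether cycloaddition which, after dechlorination and retro-aldol opening, expands cycloalkanones by two carbons to cycloalkane-1,3-diones. One ring is closed, the cyclobutanone C1–C2–C3–C4, by [2+2] (asynchronous, or stepwise with 4-exo collapse of the zwitterion) on the cyclopentene. The new centres C1 and C4 are necessarily cis-fused and should arise from attack anti to the six-membered ring; both are erased in step 12, where C1 becomes a carbonyl and C4 an enolisable CH. The step needs regioselectivity (C3 to C4, C2 to C1), which the enol ether polarity provides, and chemoselectivity, which is secured because the enol ether is the only pi-nucleophile left (the other was consumed in step 7) and is a single regioisomer owing to the quaternary C11.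

**Step 12**
Reactants: 17 dichlorocyclobutanone
Product: 19 cis-fused bicyclic cycloheptane-1,3-dione (C1 and C3 ketones; C4 CHMe; C7–OTs; C8–OTBS), via dechlorinated siloxycyclobutanone 18 (not isolated)
Conditions: Zn dust, AcOH, i-PrOH–H2O, 50 °C
Reagents that add atoms: none
Why: zinc removes both chlorines and the beta-silyloxy cyclobutanone then loses silicon and undergoes retro-aldol cleavage of the ring-fusion bond C1–C4, the known two-carbon ring expansion; the enolisable dione is favoured over the alternative C1–C2 cleavage, which would leave a non-enolisable 2-acyl ketone.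

**Step 13**
Reactants: 19 dione tosylate
Product: 21 tricyclic 1,3-dione with the C4–C7 bond (C8–OTBS), via dilithium dianion 20 (not isolated)
Conditions: LiN(i-Pr)2 (2.3 equiv), THF, −78 → 0 °C; DMPU, 0 °C → rt; then H2O
Reagents that add atoms: none
Why: beta-diketone dianion alkylation, in which the second deprotonation can occur only at C4 (C11 is quaternary) and this gamma-carbanion should displace the C7 tosylate with inversion in a 4-exo-tet closure of the kind used for copaene-type cyclobutanes; C4 and C7 are fixed by geometry (the cis fusion holds C4 on the face opposite the leaving group) and E2 is disfavoured because H6 and H8 are both cis to the tosylate.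

**Step 14**
Reactants: 21 tricyclic dione
Product: 22 (1R,3R)-diol (C8–OTBS)
Conditions: (S)-2-methyl-CBS-oxazaborolidine (0.5 equiv), BH3·SMe2, THF, −20 °C → rt; then MeOH
Reagents that add atoms: none
Why: Corey–Bakshi–Shibata reduction under catalyst control; each carbonyl lies between a quaternary carbon (large) and the C2 methylene (small), so the (S)-catalyst should give the R carbinol at both C1 and C3 (as pinacolone gives the R alcohol), i.e. the anti-1,3-diol, while the substrate's own bias should be small because the two faces of the four-carbon bridge differ only through remote C8 and C10.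

**Step 15**
Reactants: 22 diol; 23 angelic anhydride
Product: 24 C1,C3-bis-angelate (C8–OTBS)
Conditions: LiN(SiMe3)2 (2.4 equiv), THF, −78 °C; then 23 (3 equiv), −78 → 0 °C
Reagents that add atoms: none
Why: acylation of the lithium alkoxides by the anhydride at low temperature avoids nucleophilic catalysts and should keep the Z (angelate) geometry; no stereocentre is touched.

**Step 16**
Reactants: 24 bis-angelate silyl ether
Product: 25 bis-angelate C8 alcohol
Conditions: HF·pyridine, THF, 0 °C → rt
Reagents that add atoms: none
Why: fluoride-mediated desilylation under mildly acidic conditions should leave the angelates intact.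

**Step 17**
Reactants: 25 alcohol
Product: 26 target diangelate
Conditions: Dess–Martin periodinane, CH2Cl2, rt
Reagents that add atoms: none
Why: Dess–Martin oxidation gives the C8 ketone; the adjacent C7 is a bridgehead and cannot epimerise.

**Compound list**

1 | (S)-(−)-pulegone | C[C@H]1CCC(=C(C)C)C(=O)C1 | starting material
2 | (6S)-2,2,6-trimethyl-1-oxaspiro[2.5]octan-4-one | C[C@H]1CCC2(OC2(C)C)C(=O)C1 | intermediate
3 | (5S)-5-methyl-2-(phenylsulfanyl)cyclohexan-1-one | C[C@H]1CCC(Sc2ccccc2)C(=O)C1 | intermediate
4 | (5S)-5-methyl-2-(phenylsulfinyl)cyclohexan-1-one | C[C@H]1CCC(S(=O)c2ccccc2)C(=O)C1 | intermediate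
5 | (S)-5-methylcyclohex-2-en-1-one | C[C@H]1CC=CC(=O)C1 | intermediate
6 | bromomagnesium (5R)-5-methylcyclohexa-1,3-dien-1-olate | C[C@H]1C=CC=C(O[Mg]Br)C1 | intermediate
7 | tert-butyl(dimethyl){[(5R)-5-methylcyclohexa-1,3-dien-1-yl]oxy}silane | C[C@H]1C=CC=C(O[Si](C)(C)C(C)(C)C)C1 | intermediate
8 | isobutyryl chloride | CC(C)C(Cl)=O | starting material
9 | cis-fused 3-silyloxy-5,8,8-trimethylbicyclo[4.2.0]oct-2-en-7-one | O=C1[C@@H]2[C@@H](C=C(O[Si](C)(C)C(C)(C)C)C[C@H]2C)C1(C)C | intermediate
10 | cis-fused cyclopentanone (C1 ketone, C4 CHMe, C7=C8 silyl enol ether) | O=C1C(C)[C@@H]2[C@@H](C=C(O[Si](C)(C)C(C)(C)C)C[C@H]2C)C1(C)C | intermediate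
11 | C7-borane, C1-O-borane adduct | BOC1C(C)[C@@H]2[C@@H]([C@@H](B)[C@H](O[Si](C)(C)C(C)(C)C)C[C@H]2C)C1(C)C | intermediate
12 | C1,C7-diol with C8–OTBS | OC1C(C)[C@@H]2[C@@H]([C@@H](O)[C@H](O[Si](C)(C)C(C)(C)C)C[C@H]2C)C1(C)C | intermediate
13 | C7 tosylate, C1 alcohol | OC1C(C)[C@@H]2[C@@H]([C@@H](OS(=O)(=O)c3ccc(C)cc3)[C@H](O[Si](C)(C)C(C)(C)C)C[C@H]2C)C1(C)C | intermediate
14 | C1 ketone, C7 tosylate | O=C1C(C)[C@@H]2[C@@H]([C@@H](OS(=O)(=O)c3ccc(C)cc3)[C@H](O[Si](C)(C)C(C)(C)C)C[C@H]2C)C1(C)C | intermediate
15 | C1=C4 trimethylsilyl enol ether | C[Si](C)(C)OC1=C(C)[C@@H]2[C@@H]([C@@H](OS(=O)(=O)c3ccc(C)cc3)[C@H](O[Si](C)(C)C(C)(C)C)C[C@H]2C)C1(C)C | intermediate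
16 | dichloroacetyl chloride | ClC(Cl)C(Cl)=O | starting material
17 | dichlorocyclobutanone cycloadduct | O=C1C(Cl)(Cl)[C@]2(O[Si](C)(C)C)[C@@]1(C)[C@@H]3[C@@H]([C@@H](OS(=O)(=O)c4ccc(C)cc4)[C@H](O[Si](C)(C)C(C)(C)C)C[C@H]3C)C2(C)C | intermediate
18 | dechlorinated siloxycyclobutanone | O=C1C[C@]2(O[Si](C)(C)C)[C@@]1(C)[C@@H]3[C@@H]([C@@H](OS(=O)(=O)c4ccc(C)cc4)[C@H](O[Si](C)(C)C(C)(C)C)C[C@H]3C)C2(C)C | intermediate
19 | cis-fused bicyclic cycloheptane-1,3-dione tosylate | O=C1CC(=O)C(C)[C@@H]2[C@@H]([C@@H](OS(=O)(=O)c3ccc(C)cc3)[C@H](O[Si](C)(C)C(C)(C)C)C[C@H]2C)C1(C)C | intermediate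
20 | dilithium dianion of 19 | [Li]OC1=CC(O[Li])=C(C)[C@@H]2[C@@H]([C@@H](OS(=O)(=O)c3ccc(C)cc3)[C@H](O[Si](C)(C)C(C)(C)C)C[C@H]2C)C1(C)C | intermediate
21 | tricyclic 1,3-dione, C8–OTBS | O=C1CC(=O)[C@]2(C)[C@@H]3[C@@H]([C@H]2[C@H](O[Si](C)(C)C(C)(C)C)C[C@H]3C)C1(C)C | intermediate
22 | tricyclic (1R,3R)-diol, C8–OTBS | O[C@@H]1C[C@@H](O)[C@]2(C)[C@@H]3[C@@H]([C@H]2[C@H](O[Si](C)(C)C(C)(C)C)C[C@H]3C)C1(C)C | intermediate
23 | angelic anhydride, (Z)-2-methylbut-2-enoic anhydride | C/C=C(/C)C(=O)OC(=O)/C(C)=C\C | starting material
24 | bis-angelate, C8–OTBS | C/C=C(/C)C(=O)O[C@@H]1C[C@@H](OC(=O)/C(C)=C\C)[C@]2(C)[C@@H]3[C@@H]([C@H]2[C@H](O[Si](C)(C)C(C)(C)C)C[C@H]3C)C1(C)C | intermediate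
25 | bis-angelate, C8 alcohol | C/C=C(/C)C(=O)O[C@@H]1C[C@@H](OC(=O)/C(C)=C\C)[C@]2(C)[C@@H]3[C@@H]([C@H]2[C@H](O)C[C@H]3C)C1(C)C | intermediate
26 | CNP0283599.1, 2,6,6,11-tetramethyl-9-oxotricyclo[5.4.0.0(2,8)]undecane-3,5-diyl bis[(Z)-2-methylbut-2-enoate] | C/C=C(/C)C(=O)O[C@@H]1C[C@@H](OC(=O)/C(C)=C\C)[C@]2(C)[C@@H]3[C@@H]([C@H]2C(=O)C[C@H]3C)C1(C)C | target

Total step count: 17. Longest linear sequence: 17 steps (the route is fully linear from 1).

**Steps most likely to fail**

Step 13. The four-membered ring closure may be slow, so that proton transfer returns the mono-enolate, which can alkylate through C2 (six-membered ring) or through oxygen. The fallback sets out from 19 and blocks C2. Condensation with N,N-dimethylformamide dimethyl acetal (toluene, 80 °C) should give the 2-[(dimethylamino)methylidene] dione F1. KN(SiMe3)2 (THF, −78 °C → rt) can then deprotonate only C4, and the mono-enolate should close to the tricyclic aminomethylidene dione F2. Hydrolytic deformylation (dilute HCl, then K2CO3, MeOH–H2O) should return the route at 21.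

Step 5. Ketene dimerisation may outrun the cycloaddition, the ketene may add across the silyl enol ether double bond instead of the terminal one, or facial discrimination by the C10 methyl may be insufficient. The fallback sets out from 7 and uses a cationic ketene equivalent. 1-Chloro-N,N,2-trimethylprop-1-en-1-amine and AgBF4 (CH2Cl2, −60 °C → rt) give the tetramethylketeniminium ion, whose stepwise [2+2] with the terminal double bond should give the cyclobutaniminium salt F3. Mild hydrolysis (aq. NaHCO3) should return the route at 9.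

Step 14. Facial discrimination may be poor at one carbonyl, borane may enolise the dione so that reduction stalls, or the second reduction may be mismatched. The fallback sets out from 21 and uses substrate direction in two stages. NaBH4 with CeCl3·7H2O (1 equiv, MeOH, −78 °C) should reduce the less hindered C3 carbonyl to the (3R)-hydroxy ketone F4, the C3 epimer being separated and re-oxidised. Hydroxyl-directed Evans–Saksena reduction with Me4NBH(OAc)3 (MeCN–AcOH, −20 °C) should then deliver hydride to C1 from the side of the C3 hydroxyl and return the route at the anti-diol 22.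

**Further compounds**

F1 | step 13 | 2-[(dimethylamino)methylidene] derivative of dione 19 | CN(C)C=C1C(=O)C(C)[C@@H]2[C@@H]([C@@H](OS(=O)(=O)c3ccc(C)cc3)[C@H](O[Si](C)(C)C(C)(C)C)C[C@H]2C)C(C)(C)C1=O
F2 | step 13 | tricyclic 2-[(dimethylamino)methylidene]-1,3-dione with the C4–C7 bond | CN(C)C=C1C(=O)[C@]2(C)[C@@H]3[C@@H]([C@H]2[C@H](O[Si](C)(C)C(C)(C)C)C[C@H]3C)C(C)(C)C1=O
F3 | step 5 | N,N-dimethylcyclobutaniminium tetrafluoroborate corresponding to 9 | C[N+](C)=C1[C@@H]2[C@@H](C=C(O[Si](C)(C)C(C)(C)C)C[C@H]2C)C1(C)C.F[B-](F)(F)F
F4 | step 14 | tricyclic (3R)-3-hydroxy-1-ketone, C8–OTBS | O=C1C[C@@H](O)[C@]2(C)[C@@H]3[C@@H]([C@H]2[C@H](O[Si](C)(C)C(C)(C)C)C[C@H]3C)C1(C)C
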